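**Retrosynthetic overview**

1. Ring names: A is the trimethoxybenzene, B the 2,6-dimethoxycyclohexa-2,5-dienone, C the seven-membered carbocycle. Ring C consists of spiro C1', C7'H2, C8'HMe, C8HMe, C7H(OAc) and two adjacent ring A carbons, Ca (bears C7) and Cb (bears C1'). The last step is acetylation of the C7 carbinol.
2. The key disconnection is Cb–C1'. Ring C grows out of a five-membered 2,1-benzoxasilole ring (Si, O, C7, Ca, Cb). Oxidation of the tethered phenol makes C1' electrophilic, Cb attacks it ipso to silicon, and the Cb–Si bond breaks. The two-atom Si–O bridge between Cb and C7 is thereby replaced by the four-carbon bridge C1'–C7'–C8'–C8 (five to seven atoms). Ring B is dearomatised and the quaternary centre is formed in the same event.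
3. Enabling feature: C1' is the para carbon of a latent 2,6-dimethoxyphenol. Cb lies ortho and para to ring A methoxy groups. The oxygen-bearing C7 sits on the neighbouring carbon Ca, so its oxygen and Cb can be clamped by one silicon atom in a five-membered ring.
4. C8 and C8' come from C2-symmetric (2S,3S)-2,3-dimethylsuccinic anhydride. The ring B Grignard reagent opens either carbonyl to the same product, the benzylic C=O is hydrogenolysed, and ring A is added as an aryllithium to the acid. C7 is set by CBS reduction, and silicon is introduced by directed ortho-metalation.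
5. Ring order: A and B are bought as arenes, the oxasilole ring is made in step 7, and ring C forms with dearomatisation of B in step 8.

Key step: step 8

Remark: (2S,3S)-2,3-dimethylbutanedioic acid is taken as purchasable in enantiopure form (it is also accessible by classical resolution of the racemic acid).

**Step 1**
Reactants: 1 4-bromo-2,6-dimethoxyphenol
Product: 2 2-(benzyloxy)-5-bromo-1,3-dimethoxybenzene
Conditions: BnBr, K2CO3, DMF, 22 °C
Reagents that add atoms: benzyl bromide, BrCc1ccccc1
Why: Williamson ether synthesis masks the acidic phenol so that the aryl bromide can be turned into a Grignard reagent; no stereocentre is involved.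

**Step 2**
Reactants: 3 (2S,3S)-2,3-dimethylbutanedioic acid
Product: 4 (3S,4S)-3,4-dimethyloxolane-2,5-dione
Conditions: AcCl, 50 °C
Reagents that add atoms: none
Why: Dehydrative cyclisation of a 1,4-diacid through the mixed anhydride runs without base, so the two α-stereocentres are not enolised and the trans (C2-symmetric) anhydride should result.

**Step 3**
Reactants: 2 2-(benzyloxy)-5-bromo-1,3-dimethoxybenzene; 4 (3S,4S)-3,4-dimethyloxolane-2,5-dione
Product: 6 (2S,3S)-4-[4-(benzyloxy)-3,5-dimethoxyphenyl]-2,3-dimethyl-4-oxobutanoic acid, via aryl Grignard reagent 5 (not isolated)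
Conditions: Mg, THF, 40 °C; added to 4, THF, −78 to −20 °C; 1 M HCl
Reagents that add atoms: none
Why: Acylation of a Grignard reagent by a cyclic anhydride stops at the keto carboxylate, the two carbonyl groups of 4 are homotopic so only one product can form, and inverse addition at low temperature limits enolisation of C8'.

**Step 4**
Reactants: 6 (2S,3S)-4-[4-(benzyloxy)-3,5-dimethoxyphenyl]-2,3-dimethyl-4-oxobutanoic acid
Product: 7 (2S,3R)-4-(4-hydroxy-3,5-dimethoxyphenyl)-2,3-dimethylbutanoic acid
Conditions: H2 (4 bar), Pd/C, AcOH, 40 °C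
Reagents that add atoms: none
Why: Catalytic hydrogenolysis takes the electron-rich aryl ketone through the benzylic alcohol to CH2 (C7') and cleaves the benzyl ether in the same operation, and the weakly acidic medium leaves C8 and C8' untouched.

**Step 5**
Reactants: 7 (2S,3R)-4-(4-hydroxy-3,5-dimethoxyphenyl)-2,3-dimethylbutanoic acid; 8 5-bromo-1,2,3-trimethoxybenzene
Product: 10 (2S,3R)-4-(4-hydroxy-3,5-dimethoxyphenyl)-2,3-dimethyl-1-(3,4,5-trimethoxyphenyl)butan-1-one, via 3,4,5-trimethoxyphenyllithium 9 (not isolated)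
Conditions: 8, n-BuLi, THF, −78 °C; 7 pre-treated with n-BuLi (2 equiv), THF, −78 °C; mixed, −78 to 0 °C; aq NH4Cl
Reagents that add atoms: none
Why: Addition of an aryllithium to a lithium carboxylate gives a gem-diolate that is stable until work-up, so no tertiary alcohol forms and the ketone, with its α-stereocentre C8, is released only under buffered conditions.

**Step 6**
Reactants: 10 (2S,3R)-4-(4-hydroxy-3,5-dimethoxyphenyl)-2,3-dimethyl-1-(3,4,5-trimethoxyphenyl)butan-1-one
Product: 11 (1R,2S,3R)-4-(4-hydroxy-3,5-dimethoxyphenyl)-2,3-dimethyl-1-(3,4,5-trimethoxyphenyl)butan-1-ol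
Conditions: 2-methyl-CBS-oxazaborolidine (20 mol %, the enantiomer that leads to R at C7), BH3·SMe2 (2.5 equiv), THF, −20 °C; MeOH
Reagents that add atoms: none
Why: Corey–Bakshi–Shibata reduction binds the ketone with the aryl group as the large substituent and, with the chosen catalyst enantiomer, delivers hydride to the Si face, which sets C7 as R (7,8-syn) by catalyst control against the Felkin–Anh bias of the substrate.

**Step 7**
Reactants: 11 (1R,2S,3R)-4-(4-hydroxy-3,5-dimethoxyphenyl)-2,3-dimethyl-1-(3,4,5-trimethoxyphenyl)butan-1-ol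
Product: 13 (3R)-3-[(2S,3R)-4-(4-hydroxy-3,5-dimethoxyphenyl)-3-methylbutan-2-yl]-5,6,7-trimethoxy-1,1-dimethyl-1,3-dihydro-2,1-benzoxasilole, via trilithiated intermediate 12 (not isolated)
Conditions: n-BuLi (3.3 equiv), TMEDA, Et2O, 0 to 22 °C; Me2SiCl2 (1.05 equiv), −78 to 0 °C; aq NH4Cl
Reagents that add atoms: dichlorodimethylsilane, C[Si](C)(Cl)Cl
Why: Directed ortho-metalation places lithium on the ring A C–H that lies between the benzylic alkoxide and a methoxy group (ring B is shielded as its phenoxide), the aryllithium attacks Me2SiCl2 and the neighbouring alkoxide closes the five-membered ring before the remote phenoxide can react; no stereocentre is touched.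

**Step 8**
Reactants: 13 (3R)-3-[(2S,3R)-4-(4-hydroxy-3,5-dimethoxyphenyl)-3-methylbutan-2-yl]-5,6,7-trimethoxy-1,1-dimethyl-1,3-dihydro-2,1-benzoxasilole
Product: 15 (7R,8S,9R)-9-hydroxy-2,3,3',4,5'-pentamethoxy-7,8-dimethyl-6,7,8,9-tetrahydrospiro[benzo[7]annulene-5,1'-cyclohexa[2,5]dien]-4'-one, via acetoxysilyl ether 14 (not isolated)
Conditions: PhI(OAc)2 (1.1 equiv), (CF3)2CHOH–CH2Cl2 1:1 (0.005 M), −20 °C; aq NaHCO3, 22 °C
Reagents that add atoms: none
Why: Proposed new method: the free phenol exchanges a ligand at PhI(OAc)2 and loss of PhI makes C1' a phenoxenium-type electrophile; Cb attacks it ipso to silicon, the arenium ion being stabilised by the out-of-plane C–Si bond (β-silicon effect) and by the ortho and para methoxy groups, and acetate takes up the silicon, which stays on O7 until aqueous work-up. The closest known reaction types are the para–ortho' oxidative coupling of phenols with trivalent iodine reagents, which gives spirodienones including ones with seven-membered rings, and the electrophilic ipso-desilylation of arylsilanes. Ring C closes in a Friedel–Crafts mode that is endo at the Ca–Cb π bond (both carbons end up in the seven-membered ring) while the oxasilole opens, so Si and O leave the ring and C8, C8', C7' and C1' enter it. No new stereocentre forms, because C1' carries two identical ring B arms, and C7, C8 and C8' are spectators since the C7–O bond is never broken. The step needs attack at Cb rather than at the free ortho C–H, and C–C bond formation rather than loss of a C7' proton to a quinone methide or capture by oxygen. The first is secured by silicon (made more Lewis acidic by the strained five-membered ring and thus ready to bind acetate), the second by the ionising, non-nucleophilic fluoro alcohol and high dilution, and the third by O7 being tied to silicon, which also holds the side chain perpendicular to ring A, over Cb.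

**Step 9**
Reactants: 15 (7R,8S,9R)-9-hydroxy-2,3,3',4,5'-pentamethoxy-7,8-dimethyl-6,7,8,9-tetrahydrospiro[benzo[7]annulene-5,1'-cyclohexa[2,5]dien]-4'-one
Product: 16 (7R,8S,9R)-2,3,3',4,5'-pentamethoxy-7,8-dimethyl-4'-oxo-6,7,8,9-tetrahydrospiro[benzo[7]annulene-5,1'-cyclohexa[2,5]dien]-9-yl acetate
Conditions: Ac2O, pyridine, DMAP (cat.), CH2Cl2, 0 °C
Reagents that add atoms: acetic anhydride, CC(=O)OC(C)=O
Why: DMAP-catalysed acylation of a secondary alcohol breaks only the O–H bond, so C7 keeps its configuration, and the mild base leaves the dienone intact.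

**Compound list**

1 | 4-bromo-2,6-dimethoxyphenol | COc1cc(Br)cc(OC)c1O | starting material
2 | 2-(benzyloxy)-5-bromo-1,3-dimethoxybenzene | COc1cc(Br)cc(OC)c1OCc1ccccc1 | intermediate
3 | (2S,3S)-2,3-dimethylbutanedioic acid | OC(=O)[C@@H](C)[C@H](C)C(=O)O | starting material
4 | (3S,4S)-3,4-dimethyloxolane-2,5-dione | O=C1[C@@H](C)[C@H](C)C(=O)O1 | intermediate
5 | [4-(benzyloxy)-3,5-dimethoxyphenyl]magnesium bromide | COc1cc([Mg]Br)cc(OC)c1OCc1ccccc1 | intermediate
6 | (2S,3S)-4-[4-(benzyloxy)-3,5-dimethoxyphenyl]-2,3-dimethyl-4-oxobutanoic acid | COc1cc(cc(OC)c1OCc1ccccc1)C(=O)[C@@H](C)[C@H](C)C(=O)O | intermediate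
7 | (2S,3R)-4-(4-hydroxy-3,5-dimethoxyphenyl)-2,3-dimethylbutanoic acid | COc1cc(C[C@@H](C)[C@H](C)C(=O)O)cc(OC)c1O | intermediate
8 | 5-bromo-1,2,3-trimethoxybenzene | COc1cc(Br)cc(OC)c1OC | starting material
9 | 3,4,5-trimethoxyphenyllithium | COc1cc([Li])cc(OC)c1OC | intermediate
10 | (2S,3R)-4-(4-hydroxy-3,5-dimethoxyphenyl)-2,3-dimethyl-1-(3,4,5-trimethoxyphenyl)butan-1-one | COc1cc(C[C@@H](C)[C@H](C)C(=O)c2cc(OC)c(OC)c(OC)c2)cc(OC)c1O | intermediate
11 | (1R,2S,3R)-4-(4-hydroxy-3,5-dimethoxyphenyl)-2,3-dimethyl-1-(3,4,5-trimethoxyphenyl)butan-1-ol | COc1cc(C[C@@H](C)[C@H](C)[C@@H](O)c2cc(OC)c(OC)c(OC)c2)cc(OC)c1O | intermediate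
12 | trilithiated 11 (phenoxide, C7 alkoxide, Cb–Li) | COc1cc(C[C@@H](C)[C@H](C)[C@@H](O[Li])c2cc(OC)c(OC)c(OC)c2[Li])cc(OC)c1O[Li] | intermediate
13 | (3R)-3-[(2S,3R)-4-(4-hydroxy-3,5-dimethoxyphenyl)-3-methylbutan-2-yl]-5,6,7-trimethoxy-1,1-dimethyl-1,3-dihydro-2,1-benzoxasilole | COc1cc(C[C@@H](C)[C@H](C)[C@H]2O[Si](C)(C)c3c(OC)c(OC)c(OC)cc32)cc(OC)c1O | intermediate
14 | C7 O-[acetoxy(dimethyl)silyl] ether of 15 | COC1=CC2(C=C(OC)C1=O)C[C@@H](C)[C@H](C)[C@@H](O[Si](C)(C)OC(C)=O)c1cc(OC)c(OC)c(OC)c12 | intermediate
15 | (7R,8S,9R)-9-hydroxy-2,3,3',4,5'-pentamethoxy-7,8-dimethyl-6,7,8,9-tetrahydrospiro[benzo[7]annulene-5,1'-cyclohexa[2,5]dien]-4'-one | COC1=CC2(C=C(OC)C1=O)C[C@@H](C)[C@H](C)[C@@H](O)c1cc(OC)c(OC)c(OC)c12 | intermediate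
16 | (7R,8S,9R)-2,3,3',4,5'-pentamethoxy-7,8-dimethyl-4'-oxo-6,7,8,9-tetrahydrospiro[benzo[7]annulene-5,1'-cyclohexa[2,5]dien]-9-yl acetate | COC1=CC2(C=C(OC)C1=O)C[C@@H](C)[C@H](C)[C@@H](OC(C)=O)c1cc(OC)c(OC)c(OC)c12 | target

Total step count: 9. Longest linear sequence: 8 steps (1, 3, 4, 5, 6, 7, 8, 9).

**Steps most likely to fail**

**Step 8 (proposed new method).** Several processes may compete. The phenoxenium intermediate may lose a C7' proton to give a quinone methide. The arylsilane may be protodesilylated by the acidic medium before oxidation. Attack may occur through the free ortho C–H with the oxasilole left intact. The product may suffer an acid-induced aryl 1,2-shift (dienone–phenol rearrangement).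

The fallback sets out from 11 and comes back at 16, and it uses only the known oxidative phenol coupling. Ac2O and pyridine convert 11 into the diacetate F1. Pyrrolidine in CH2Cl2 at 0 °C cleaves only the aryl ester to give the C7 monoacetate phenol F2. PhI(OCOCF3)2 in CF3CH2OH at −40 °C then couples C1' with the ortho C–H of ring A to give 16 directly.

**Step 7.** The triple deprotonation may stay incomplete because of poor solubility of the polyanion. Lithiation may stray to ring B, or the chlorosilane may be consumed at the phenoxide.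

The fallback sets out from 8 (with 7) and comes back at 13, and it carries the silicon in the ring A building block. LDA in the presence of Me2SiHCl (in situ quench, THF, −78 °C) silylates the C–H of 8 between Br and OMe to give (6-bromo-2,3,4-trimethoxyphenyl)dimethylsilane F3. Bromine–lithium exchange with n-BuLi gives the aryllithium F4. Added to the dilithium salt of 7 as in step 5, F4 gives the ortho-silyl ketone F5. CBS reduction as in step 6, with the catalyst enantiomer that sets C7 as R, gives the ortho-silyl alcohol F6. Catalytic KOt-Bu then effects the dehydrogenative Si–O ring closure to 13.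

**Step 6.** Facial selectivity may be poor, because catalyst control has to override the Felkin–Anh preference of the α-branched ketone, and the free phenol consumes borane.

The fallback sets out from 7 and comes back at 11, and it turns the substrate bias to advantage by exchanging the roles of hydride and aryl group. EDC and MeNHOMe·HCl convert 7 into the Weinreb amide F7, and DIBAL-H (THF, −78 °C) gives the aldehyde F8. Felkin–Anh addition of excess aryllithium 9 (THF, −78 °C) should then give the 7,8-syn alcohol 11.

**Further compounds**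

F1 | step 8 | (1R,2S,3R)-4-(4-acetoxy-3,5-dimethoxyphenyl)-2,3-dimethyl-1-(3,4,5-trimethoxyphenyl)butyl acetate | COc1cc(C[C@@H](C)[C@H](C)[C@@H](OC(C)=O)c2cc(OC)c(OC)c(OC)c2)cc(OC)c1OC(C)=O
F2 | step 8 | (1R,2S,3R)-4-(4-hydroxy-3,5-dimethoxyphenyl)-2,3-dimethyl-1-(3,4,5-trimethoxyphenyl)butyl acetate | COc1cc(C[C@@H](C)[C@H](C)[C@@H](OC(C)=O)c2cc(OC)c(OC)c(OC)c2)cc(OC)c1O
F3 | step 7 | (6-bromo-2,3,4-trimethoxyphenyl)dimethylsilane | COc1cc(Br)c([SiH](C)C)c(OC)c1OC
F4 | step 7 | [2-(dimethylsilyl)-3,4,5-trimethoxyphenyl]lithium | COc1cc([Li])c([SiH](C)C)c(OC)c1OC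
F5 | step 7 | (2S,3R)-1-[2-(dimethylsilyl)-3,4,5-trimethoxyphenyl]-4-(4-hydroxy-3,5-dimethoxyphenyl)-2,3-dimethylbutan-1-one | COc1cc(C[C@@H](C)[C@H](C)C(=O)c2cc(OC)c(OC)c(OC)c2[SiH](C)C)cc(OC)c1O
F6 | step 7 | (1R,2S,3R)-1-[2-(dimethylsilyl)-3,4,5-trimethoxyphenyl]-4-(4-hydroxy-3,5-dimethoxyphenyl)-2,3-dimethylbutan-1-ol | COc1cc(C[C@@H](C)[C@H](C)[C@@H](O)c2cc(OC)c(OC)c(OC)c2[SiH](C)C)cc(OC)c1O
F7 | step 6 | (2S,3R)-4-(4-hydroxy-3,5-dimethoxyphenyl)-N-methoxy-N,2,3-trimethylbutanamide | COc1cc(C[C@@H](C)[C@H](C)C(=O)N(C)OC)cc(OC)c1O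
F8 | step 6 | (2S,3R)-4-(4-hydroxy-3,5-dimethoxyphenyl)-2,3-dimethylbutanal | COc1cc(C[C@@H](C)[C@H](C)C=O)cc(OC)c1O
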